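**Retrosynthetic overview**

- The target is a depside with no stereocentre. Its last step is acidolysis of a tert-butyl ester that masks the ring B carboxylic acid.
- The key disconnection is the aryl C–O bond between the ester oxygen and C4 of ring B. It rests on this feature: C4 of ring B is flanked only by C3–H and C5–H, whereas the acyl carbon on C1 of ring A is buried between the C2 heptyl and C6 methoxy groups. The ester is therefore made from the ring A carboxylate as oxygen nucleophile and a ring B arylboronic acid under copper mediation.
- The boron is placed on ring B by sterically controlled iridium C–H borylation of tert-butyl 2-heptyl-6-methoxybenzoate, where C4–H is the only ring hydrogen without an ortho substituent.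
- Both heptyl chains come from benzylic hexylation of the corresponding o-toluic acid dianions with 1-bromohexane.
- No ring is formed; both benzene rings are purchased.

Key step: step 6

Remark: ring A is the acyl ring (2-heptyl-4,6-dimethoxybenzoyl). Ring B carries the free carboxylic acid and is numbered from its carboxyl-bearing carbon as C1. Both toluic acids, 1-bromohexane and bis(pinacolato)diboron are assumed to be purchasable.

**Route**

Step 1
Reactants: 1 2,4-dimethoxy-6-methylbenzoic acid; 2 1-bromohexane
Product: 4 2-heptyl-4,6-dimethoxybenzoic acid, via benzylic dilithio dianion 3 (not isolated)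
Conditions: LiN(iPr)2 (2.3 equiv, commercial solution), THF, −78 to 0 °C; then 2 (1.2 equiv), −78 °C to rt; aq. HCl work-up
Reagents that add atoms: none
Why: Two equivalents of amide base should give the carboxylate and then the benzylic lithio species stabilised by the ortho carboxylate, which the primary bromide alkylates by SN2 (lateral alkylation of an o-toluic acid dianion); the product CH2 is less acidic, so a second alkylation is not expected.

Step 2
Reactants: 5 2-methoxy-6-methylbenzoic acid; 2 1-bromohexane
Product: 7 2-heptyl-6-methoxybenzoic acid, via benzylic dilithio dianion 6 (not isolated)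
Conditions: LiN(iPr)2 (2.3 equiv, commercial solution), THF, −78 to 0 °C; then 2 (1.2 equiv), −78 °C to rt; aq. HCl work-up
Reagents that add atoms: none
Why: The same lateral lithiation–alkylation of an o-toluic acid dianion applies; the benzylic anion conjugated with the carboxylate is the thermodynamic site of the second deprotonation and should be hexylated cleanly by the primary bromide.

Step 3
Reactants: 7 2-heptyl-6-methoxybenzoic acid
Product: 8 tert-butyl 2-heptyl-6-methoxybenzoate
Conditions: tert-butyl 2,2,2-trichloroacetimidate (2.5 equiv), CH2Cl2/cyclohexane, rt
Reagents that add atoms: tert-butyl 2,2,2-trichloroacetimidate, CC(C)(C)OC(=N)C(Cl)(Cl)Cl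
Why: The acid protonates the imidate and the carboxylate oxygen captures the tert-butyl cation (imidate O-alkylation), so the ester forms at oxygen and the hindrance at the 2,6-disubstituted acyl carbon does not matter.

Step 4
Reactants: 8 tert-butyl 2-heptyl-6-methoxybenzoate; 9 bis(pinacolato)diboron
Product: 10 tert-butyl 2-heptyl-6-methoxy-4-(4,4,5,5-tetramethyl-1,3,2-dioxaborolan-2-yl)benzoate
Conditions: [Ir(OMe)(cod)]2 (1.5 mol%), 4,4'-di-tert-butyl-2,2'-bipyridine (3 mol%), 9 (1.0 equiv), cyclohexane, 80 °C
Reagents that add atoms: none
Why: Iridium-catalysed aromatic C–H borylation through a trivalent iridium tris(boryl) complex avoids C–H bonds next to substituents, so of the three ring hydrogens only C4–H, which lies between C3–H and C5–H, should react; the ester, ether and alkyl chain are inert.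

Step 5
Reactants: 10 tert-butyl 2-heptyl-6-methoxy-4-(4,4,5,5-tetramethyl-1,3,2-dioxaborolan-2-yl)benzoate
Product: 11 [4-(tert-butoxycarbonyl)-3-heptyl-5-methoxyphenyl]boronic acid
Conditions: NaIO4 (3 equiv), NH4OAc (3 equiv), acetone/H2O 1:1, rt
Reagents that add atoms: water, O
Why: The pinacol ester equilibrates with boronic acid and pinacol in the buffered aqueous medium and periodate cleaves the released 1,2-diol to acetone (glycol cleavage), which pulls the hydrolysis to completion at near-neutral pH where the tert-butyl ester is stable.

Step 6
Reactants: 4 2-heptyl-4,6-dimethoxybenzoic acid (2 equiv, excess recoverable by base extraction); 11 [4-(tert-butoxycarbonyl)-3-heptyl-5-methoxyphenyl]boronic acid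
Product: 12 4-(tert-butoxycarbonyl)-3-heptyl-5-methoxyphenyl 2-heptyl-4,6-dimethoxybenzoate
Conditions: Cu(OTf)2 (0.4 equiv), urea (1 equiv), EtOAc, 60 °C, open to air
Reagents that add atoms: none
Why: This is a Chan–Lam-type oxidative C–O coupling: acid 4 displaces triflate on divalent copper to give a copper carboxylate, the aryl group of 11 passes from boron to copper, the aryl copper carboxylate is oxidised to trivalent copper, and reductive elimination forms the O–C4 bond and releases monovalent copper, which air returns to the divalent state. The closest known reaction is the Cu(OTf)2/urea-promoted O-arylation of carboxylic acids with arylboronic acids, which tolerates esters and aryl ethers. No ring is closed and no stereocentre is formed. The step needs chemoselectivity for carboxylate arylation over hydroxylation, homocoupling and protodeboronation of the boronic acid, and it needs the new bond at C4 of ring B; the site is fixed by the boron atom, and the chemoselectivity is helped because the reacting oxygen of 4 lies outside the pocket of the C2 heptyl and C6 methoxy groups, the boronic acid has no ortho substituent, and its para ester favours C–O reductive elimination. Urea buffers the triflic acid released on carboxylate exchange, which should protect the tert-butyl ester from acidolysis and the electron-rich acid 4 from protodecarboxylation.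

Step 7
Reactants: 12 4-(tert-butoxycarbonyl)-3-heptyl-5-methoxyphenyl 2-heptyl-4,6-dimethoxybenzoate
Product: 13 2-heptyl-4-[(2-heptyl-4,6-dimethoxybenzoyl)oxy]-6-methoxybenzoic acid (target)
Conditions: CF3CO2H/CH2Cl2 1:4, 0 °C to rt
Reagents that add atoms: none
Why: Acidolysis of the tert-butyl ester proceeds by alkyl–oxygen cleavage with loss of isobutene, so no attack at the hindered ring B carbonyl is needed, and the aryl ester and methyl ethers should survive.

**Compound list**

1 | 2,4-dimethoxy-6-methylbenzoic acid | Cc1cc(OC)cc(OC)c1C(=O)O | starting material
2 | 1-bromohexane | CCCCCCBr | starting material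
3 | dilithium salt of the benzylic dianion of 1 | [Li+].[Li+].[CH2-]c1cc(OC)cc(OC)c1C(=O)[O-] | intermediate
4 | 2-heptyl-4,6-dimethoxybenzoic acid | CCCCCCCc1cc(OC)cc(OC)c1C(=O)O | intermediate
5 | 2-methoxy-6-methylbenzoic acid | Cc1cccc(OC)c1C(=O)O | starting material
6 | dilithium salt of the benzylic dianion of 5 | [Li+].[Li+].[CH2-]c1cccc(OC)c1C(=O)[O-] | intermediate
7 | 2-heptyl-6-methoxybenzoic acid | CCCCCCCc1cccc(OC)c1C(=O)O | intermediate
8 | tert-butyl 2-heptyl-6-methoxybenzoate | CCCCCCCc1cccc(OC)c1C(=O)OC(C)(C)C | intermediate
9 | bis(pinacolato)diboron | CC1(C)OB(OC1(C)C)B1OC(C)(C)C(C)(C)O1 | starting material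
10 | tert-butyl 2-heptyl-6-methoxy-4-(4,4,5,5-tetramethyl-1,3,2-dioxaborolan-2-yl)benzoate | CCCCCCCc1cc(B2OC(C)(C)C(C)(C)O2)cc(OC)c1C(=O)OC(C)(C)C | intermediate
11 | [4-(tert-butoxycarbonyl)-3-heptyl-5-methoxyphenyl]boronic acid | CCCCCCCc1cc(B(O)O)cc(OC)c1C(=O)OC(C)(C)C | intermediate
12 | 4-(tert-butoxycarbonyl)-3-heptyl-5-methoxyphenyl 2-heptyl-4,6-dimethoxybenzoate | CCCCCCCc1cc(OC(=O)c2c(CCCCCCC)cc(OC)cc2OC)cc(OC)c1C(=O)OC(C)(C)C | intermediate
13 | 2-heptyl-4-[(2-heptyl-4,6-dimethoxybenzoyl)oxy]-6-methoxybenzoic acid | CCCCCCCc1cc(OC(=O)c2c(CCCCCCC)cc(OC)cc2OC)cc(OC)c1C(=O)O | target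

**Step count**

Total steps: 7. Longest linear sequence: 6 (steps 2, 3, 4, 5, 6, 7).

**Steps most likely to fail and fallbacks**

Step 6. Transmetalation to the copper carboxylate may be slow, so that hydroxylation, homocoupling or protodeboronation of the boronic acid takes over, and the tert-butyl group may be lost to adventitious acid before coupling. The fallback forms the ester from the acyl side through an activated acid. It sets out from 11 and 4 and returns at 12. Boronic acid 11 would be oxidised with H2O2/NaOH in THF/H2O at 0 °C to tert-butyl 2-heptyl-4-hydroxy-6-methoxybenzoate F1. Acid 4 would be converted with oxalyl chloride and catalytic DMF in CH2Cl2 to 2-heptyl-4,6-dimethoxybenzoyl chloride F2. The electron-rich 2,6-disubstituted aroyl chloride ionises readily towards an acylium-like species, so acylation of phenol F1 with F2 (Et3N, catalytic DMAP, toluene, 80 °C) should give 12.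

Step 2. Lateral deprotonation of the carboxylate may be incomplete, or ring metalation next to the methoxy group and over-alkylation may compete. The fallback reverses the order of esterification and alkylation so that a monoanion of a bulky ester is alkylated. It sets out from 5 and returns at 8. Acid 5 would be esterified with tert-butyl 2,2,2-trichloroacetimidate to tert-butyl 2-methoxy-6-methylbenzoate F3. Treatment with LiN(iPr)2 in THF at −78 °C should give the o-toluate benzylic lithio ester F4, whose tert-butyl group suppresses self-condensation, and alkylation with 2 should give 8 directly.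

Step 5. Unmasking of the pinacol ester may stall, or the C–B bond may be oxidised by periodate and the product lost in boroxine mixtures on purification. The fallback removes pinacol by transesterification instead of diol cleavage. It sets out from 10 and returns at 11. Stirring 10 with diethanolamine in diethyl ether should precipitate the diethanolamine boronate adduct F5. Brief biphasic treatment of F5 with dilute aqueous HCl and ether at rt should release 11 without touching the tert-butyl ester.

**Further compounds**

F1 | step 6 | tert-butyl 2-heptyl-4-hydroxy-6-methoxybenzoate | CCCCCCCc1cc(O)cc(OC)c1C(=O)OC(C)(C)C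
F2 | step 6 | 2-heptyl-4,6-dimethoxybenzoyl chloride | CCCCCCCc1cc(OC)cc(OC)c1C(Cl)=O
F3 | step 2 | tert-butyl 2-methoxy-6-methylbenzoate | Cc1cccc(OC)c1C(=O)OC(C)(C)C
F4 | step 2 | benzylic lithio derivative of tert-butyl 2-methoxy-6-methylbenzoate | [Li+].[CH2-]c1cccc(OC)c1C(=O)OC(C)(C)C
F5 | step 5 | diethanolamine adduct of the ring B boronic acid (tert-butyl 4-(1,3,6,2-dioxazaborocan-2-yl)-2-heptyl-6-methoxybenzoate, N→B chelate) | CCCCCCCc1cc([B-]23OCC[NH+]2CCO3)cc(OC)c1C(=O)OC(C)(C)C
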